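The pitfall with a run that flattens is to scale its last reading as a fixed share of the Q charged, as if every flask turned the same part of its charge.

the same everywhere: J 0.800 M
- north-east: Q 0.400 M
- north-west: Q 0.600 M
- east: Q 0.980 M; time 98 min

- north-east run (time / min: [G] / M): 3.9: 0.0058; 6.2: 0.0094; 9.8: 0.0237; 16: 0.0443; 25: 0.0724; 39: 0.1017; 62: 0.1278; 98: 0.1387
- north-west run (time / min: [G] / M): 3.9: 0.0071; 6.2: 0.0138; 9.8: 0.0317; 16: 0.0627; 25: 0.1000; 39: 0.1391; 62: 0.1727; 98: 0.1875

(readings scatter by 0.002 M)

- Overall: Q + J -> G.
- Constant volume, constant temperature.
- The analysis sees a species whether free or bound.
- "The second partner" is J.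
- An order is taken over about fifteen percent of the charge, up and down.

* the exponent of [Q] in the starting rate at the charge of the north-east run (at the point where two percent of the Q have become G) (one fixed amount of G, the same in the runs compared)
* G in the east run at 98 min, as a share of the Q charged

Does that share hold between the two runs? It does not: if I count turnovers, meaning G at 98 min per Q charged, which is the conversion at that one time, the north-east run gives 34.7% and the north-west run 31.2%, a smaller share than the north-east run, though it was charged with more Q.

Is that gap more than scatter? I put it as the turnover penalty, the fall in turnover per molar of extra Q charged, at one fixed time and one charge of J, and the two readings give 0.171 M⁻¹ with a scatter of 0.0300 M⁻¹, so the penalty stands clear of the noise.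

But any two runs draw a line, so why trust it for the east flask? I hold it as a bet, since the step from the north-west charge to the east charge is nearly twice the step between the two runs, yet charging that penalty on the north-west turnover gives my own figure for the east run, 24.7%.

And the forecast? It gives an order in Q of 0.85 and 28% for the east run, reading the flattening thus: “This looks like an equilibrium or something close to it”; its east figure stands higher than mine, and I offer no order of my own.

The east run turns 25.2% of its Q charged into G at 98 min, and the order in Q at the north-east charge comes to 0.58, against the forecast's 0.85.

Q → Z (0.08160 min⁻¹); Z + J → G (0.07500 M⁻¹ min⁻¹); Z → E (0.06420 min⁻¹); Q + J ⇌ QJ, settled at all times (1.630 M⁻¹); 2 Q → Gu (0.09300 M⁻¹ min⁻¹) At the same small amount of G, the north-west rate of 0.0033 M min⁻¹ is 1.2 times the north-east rate of 0.0026 M min⁻¹. The penalty of 0.171 M⁻¹, charged on the north-west turnover, gave 24.7% for the east run, 0.50 percentage points below the flask. Reckoned from the north-west run to the east run, the penalty comes to 0.159 M⁻¹.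

The earlier runs and the new flask were generated by integration on assumed constants.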